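The route rests on C11, the lactone carbon on C7, serving as a temporary one-carbon bridge to C2. C2 and C7 lie 1,6 across the ten-membered carbocycle, so ring C1–C10 is the periphery of a bicyclo[4.4.1]undecane. One [6+4] cycloaddition of a 2-alkoxy-4-methyltropone (C11 and C2–C7) with a 2-silyloxy-3-methylbutadiene (C8, C9, C10, C1) forms C7–C8 and C1–C2 and sets C7. Its precursors are two flat achiral partners: the PMB ether of 4-methyltropolone and the TBS dienol ether of isopropenyl methyl ketone. The convex face of the bicycle then controls C3, C6, C9 and C10 before ketol cleavage of C2–C11 releases the ring.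

Key step: step 5

Remarks on the chemistry (assumptions)
- Germacrane numbering (C1–C15) is used for every ring intermediate; β is the face on which C11 leaves C7 (in the bicyclic compounds the convex face that carries the C11 bridge), α the opposite, concave face.
- In the dichloroketene route the two ketene carbons are inserted into the double bond that reacts, so a methyl group on C1 of cyclopenta-1,3-diene would end at C5 (or C3) of the tropolone; only the sp3 carbon C5 (or C2) leads to C4, hence the 5-methyl isomer, whose two double bonds are equivalent, is made and trapped cold.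
- Compounds 3 to 5 are racemic or achiral (one enantiomer of 5 is drawn); these stereocentres vanish in step 2.
- For the copper catalyst in step 5, the ligand antipode (both are commercial) is chosen so that 10 results.

Step 1
Reactants: 1 sodium cyclopentadienide; 2 trichloroacetyl chloride
Product: 5 rac-7,7-dichloro-4-methylbicyclo[3.2.0]hept-2-en-6-one (cis-fused; methyl anti to the four-membered ring), via 5-methylcyclopenta-1,3-diene 3 (not isolated), via dichloroketene 4 (not isolated)
Conditions: MeI, THF, −30 °C; cold pentane/ice-water work-up (≤0 °C); then 2, Zn–Cu, DME/Et2O, 0 °C, ultrasound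
Reagents that add atoms: iodomethane, CI
Why: SN2 methylation of the cyclopentadienide gives the 5-methyl isomer, which is kept cold so that no 1,5-hydrogen shift occurs, and the Staudinger [2+2] ketene cycloaddition of dichloroketene (from 2 and zinc) then takes place at either of the two equivalent double bonds, anti to the methyl group and with the carbonyl carbon on the diene terminus, so that the methyl group sits on the sp3 carbon next to the carbonyl-bearing ring-fusion carbon.

Step 2
Reactants: 5
Product: 6 4-methyltropolone (2-hydroxy-4-methylcyclohepta-2,4,6-trien-1-one)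
Conditions: NaOH, AcOH, H2O, reflux
Reagents that add atoms: water, O
Why: Solvolytic ring expansion of the α,α-dichlorocyclobutanone (the classical tropolone synthesis from dichloroketene adducts) cleaves the ring-fusion bond, hydrolyses the CCl2 group and loses two HCl to give the hydroxytropone with the methyl group at C4 (equivalent to C6 by tautomerism).

Step 3
Reactants: 6
Product: 7 2-[(4-methoxybenzyl)oxy]-4-methyltropone
Conditions: PMBCl, K2CO3, DMF, 50 °C; chromatography (the 2-alkoxy-6-methyl regioisomer is removed and returned to 6 with TFA)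
Reagents that add atoms: 4-methoxybenzyl chloride, COc1ccc(CCl)cc1
Why: Williamson O-alkylation of the tautomeric tropolone gives both ethers, of which the 4-methyl isomer is kept, and the benzyl-type ether is chosen because it offers a single ether oxygen for five-membered chelation with the carbonyl group in step 5 and can later be removed oxidatively beside an endoperoxide and a silyl ether.

Step 4
Reactants: 8 3-methylbut-3-en-2-one
Product: 9 2-(tert-butyldimethylsilyloxy)-3-methylbuta-1,3-diene
Conditions: TBSOTf, Et3N, Et2O, 0 °C
Reagents that add atoms: tert-butyldimethylsilyl trifluoromethanesulfonate, CC(C)(C)[Si](C)(C)OS(=O)(=O)C(F)(F)F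
Why: Soft enolisation of the methyl ketone at its methyl group and O-silylation (silyl dienol ether formation) give the cross-conjugated 2-silyloxydiene.

Step 5
Reactants: 7 2-[(4-methoxybenzyl)oxy]-4-methyltropone; 9 2-(tert-butyldimethylsilyloxy)-3-methylbuta-1,3-diene
Product: 10 [6+4] adduct, bicyclo[4.4.1]undeca-2,4,8-trien-11-one with C11=O bridging C2 and C7 on the β face, bridgehead C2–OPMB, C3=C4(Me)–C5=C6 diene, 7α-H and C9(OTBS)=C10(Me) enol ether
Conditions: [Cu(t-Bu-box)](SbF6)2 (10 mol %; the antipode that gives 10), 4 Å MS, CH2Cl2, −40 → −20 °C, slow addition of 9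
Reagents that add atoms: none
Why: Proposed new method: the copper(II) bis(oxazoline) Lewis acid is expected to bind 7 in a five-membered chelate through the C11 carbonyl oxygen and the C2 ether oxygen, which lowers the tropone LUMO and leaves one face of the flat π system open, so that the enol ether terminus C8 of 9 adds to C7 and the silyloxyallyl cation terminus C1 is then captured by C2 of the copper trienolate, in sum a suprafacial [6π+4π] cycloaddition that may be concerted and asynchronous or stepwise (vinylogous Mukaiyama–Michael addition, then ring closure). The closest known reactions are the thermal and Lewis-acid-promoted racemic [6+4] cycloadditions of tropones with 1,3-dienes, 2-silyloxydienes included, and copper–box-catalysed additions of silyl enol ethers to chelating α-alkoxy carbonyl compounds. The new seven-membered ring C7–C8–C9–C10–C1–C2–C11, and with it the ten-membered carbocycle as the periphery of the bicycle, is closed by cycloaddition across the termini of the triene and the diene, not by end-to-end cyclisation of a chain. The two new stereocentres are the bridgeheads C2 and C7: their relative configuration is fixed because a one-atom bridge can only be cis, and their absolute configuration is set by the face of the chelated tropone that the tert-butyl groups of the ligand leave open. The step needs [6+4] over [4+2] and [8+2], which the s-cis-accessible 2-silyloxydiene and the large LUMO coefficients at C2 and C7 of the activated tropone favour, and it needs the C8-to-C7 orientation, which is secured because C2 is shielded and made less electrophilic by its alkoxy group while the enol ether CH2 is the nucleophilic end of the diene.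

Step 6
Reactants: 10
Product: 12 9,11-diketone with 10β-methyl (exo), via 10α-methyl diketone 11 (not isolated)
Conditions: TBAF·3H2O, THF, 0 °C; then DBU, rt
Reagents that add atoms: none
Why: Fluoride cleaves the silyl enol ether to the C9 ketone, and base-mediated epimerisation through the enolate (thermodynamic control) should place the C10 methyl group in the equatorial exo position on the convex face, because the endo epimer 11 suffers a 1,3-syn interaction with C3 of the diene bridge.

Step 7
Reactants: 12
Product: 13 9α-hydroxy 11-ketone (endo, axial OH; 10β-methyl)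
Conditions: L-Selectride (1.05 equiv), THF, −78 °C; aq. NH4Cl
Reagents that add atoms: none
Why: The bulky hydride (steric approach control) should reduce the C9 ketone in preference to the bridging C11 ketone, which is flanked by the quaternary C2, and should attack from the open convex face away from the diene bridge, so that the hydroxyl group ends up on the concave α face.

Step 8
Reactants: 13
Product: 15 9β-hydroxy 11-ketone, via 9β-(4-nitrobenzoate) 14 (not isolated)
Conditions: 4-O2NC6H4CO2H, PPh3, DIAD, THF, 0 °C → rt; then K2CO3, MeOH, rt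
Reagents that add atoms: 4-nitrobenzoic acid, O=C(O)c1ccc(cc1)[N+](=O)[O-]
Why: Mitsunobu esterification displaces the activated axial oxygen by SN2 from the open convex side, as in the inversion of other axial cyclic alcohols, which sets the 9β configuration of the target, and the activated ester is methanolysed in the same flask.

Step 9
Reactants: 15
Product: 16 9β-OTBS 11-ketone
Conditions: TBSOTf, 2,6-lutidine, CH2Cl2, −78 → 0 °C
Reagents that add atoms: tert-butyldimethylsilyl trifluoromethanesulfonate, CC(C)(C)[Si](C)(C)OS(=O)(=O)C(F)(F)F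
Why: Silylation of the secondary alcohol protects O9 for the organometallic steps and prevents hemiketal formation with the C11 ketone, without touching a stereocentre.

Step 10
Reactants: 16
Product: 17 3β,6β-epidioxide (endoperoxide) with Z-C4=C5
Conditions: O2, tetraphenylporphyrin (cat.), visible light, CH2Cl2, −20 °C
Reagents that add atoms: oxygen, O=O
Why: [4+2] cycloaddition of singlet oxygen to the s-cis diene held in the seven-membered ring should occur on the convex face beside the one-atom C11 bridge and away from the C8–C1 bridge, which sets 3β-O as in the target and 6β-O (inverted in step 17) and leaves C4=C5 as the Z alkene.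

Step 11
Reactants: 17
Product: 18 bridgehead 2-hydroxy 11-ketone (α-ketol) endoperoxide
Conditions: DDQ, CH2Cl2/pH 7 buffer, 0 °C → rt
Reagents that add atoms: none
Why: Oxidative PMB ether cleavage (benzylic hydride abstraction by DDQ and hydrolysis of the oxocarbenium ion) frees the tertiary hydroxyl group under neutral conditions that leave the endoperoxide, the silyl ether and the alkene intact.

Step 12
Reactants: 18
Product: 19 ring-opened methyl ester: ten-membered 2-ketone with 3β,6β-epidioxy bridge, Z-C4=C5, 7β-CO2Me (carboxyl carbon C11), 9β-OTBS and 10β-methyl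
Conditions: Pb(OAc)4, MeOH/PhH, 0 °C
Reagents that add atoms: methanol, CO
Why: Lead tetraacetate cleavage of the α-ketol (Criegee-type cleavage through the methanol hemiketal) breaks C2–C11 irreversibly, makes C2 a ketone and C11 the methyl ester on C7, and opens the bicycle to the ten-membered ring, while the endoperoxide keeps O3 from forming a cleavable 2,3-diol.

Step 13
Reactants: 19
Product: 21 2β,3β,6β-triol methyl ester, via 3β,6β-dihydroxy-2-ketone 20 (not isolated)
Conditions: thiourea, MeOH, 0 °C → rt; solvent exchange; then Zn(BH4)2, Et2O, −20 °C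
Reagents that add atoms: none
Why: Thiourea reduces the O–O bond to the cis-3,6-diol without touching the alkene, and the sensitive α-hydroxy ketone is reduced at once by zinc borohydride under Cram chelation control (zinc bridging O2 and O3, hydride from the outer face opposite C4), which should set the 2β hydroxyl cis to O3.

Step 14
Reactants: 21
Product: 22 2,3-O-isopropylidene 6-O-(2-methoxyprop-2-yl) methyl ester
Conditions: 2-methoxypropene (excess), PPTS (cat.), CH2Cl2, 0 °C
Reagents that add atoms: 2-methoxypropene, C=C(C)OC
Why: Acid-catalysed ketalisation converts the cis-1,2-diol into its acetonide and the remaining allylic C6 hydroxyl into the far more acid-labile MOP mixed ketal in one operation.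

Step 15
Reactants: 22
Product: 24 7β-acetyl compound (methyl ketone, C11=O with C13 methyl), via Weinreb amide 23 (not isolated)
Conditions: MeNHOMe·HCl, i-PrMgCl, THF, −20 °C; then MeMgBr, 0 °C
Reagents that add atoms: methylmagnesium bromide, C[Mg]Br
Why: Aminolysis of the ester by the magnesium amide of N,O-dimethylhydroxylamine and Grignard addition to the Weinreb amide (chelated tetrahedral intermediate, no over-addition) give the methyl ketone and so introduce C13.

Step 16
Reactants: 24
Product: 26 6β-hydroxy enol triflate (C11(OTf)=C13H2), via 6-O-MOP enol triflate 25 (not isolated)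
Conditions: KHMDS, THF, −78 °C; PhNTf2, −78 → 0 °C; then PPTS, MeOH, 0 °C
Reagents that add atoms: N-phenylbis(trifluoromethanesulfonimide), O=S(=O)(N(c1ccccc1)S(=O)(=O)C(F)(F)F)C(F)(F)F
Why: Kinetic deprotonation at the methyl group and O-triflation of the less substituted enolate (enol triflate formation) leave the C7 stereocentre untouched, and brief acid-catalysed methanolysis removes the MOP ketal much faster than the acetonide.

Step 17
Reactants: 26
Product: 28 6α-hydroxy enol triflate, via 6α-(4-nitrobenzoate) 27 (not isolated)
Conditions: 4-O2NC6H4CO2H, PPh3, DIAD, THF, 0 °C; then K2CO3, MeOH, 0 °C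
Reagents that add atoms: 4-nitrobenzoic acid, O=C(O)c1ccc(cc1)[N+](=O)[O-]
Why: Intermolecular Mitsunobu esterification inverts the allylic C6 carbinol by SN2 (attack at the trisubstituted C4 terminus being disfavoured), which brings O6 to the α face, trans to C11 on C7, and mild methanolysis frees the alcohol.

Step 18
Reactants: 28
Product: 29 6α,12-olide (trans-fused α-methylene-γ-butyrolactone) with 2,3-acetonide and 9β-OTBS
Conditions: Pd(PPh3)4 (5 mol %), CO (1 atm), Et3N, MeCN, 50 °C
Reagents that add atoms: carbon monoxide, [C-]#[O+]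
Why: Palladium-catalysed carbonylative lactonisation of the hydroxy vinyl triflate (oxidative addition, CO insertion, 5-exo capture of the acyl-palladium by O6) introduces C12 and closes the lactone with retention at C6 and C7.

Step 19
Reactants: 29
Product: 30 9β-hydroxy lactone acetonide
Conditions: HF·pyridine, pyridine, THF, 0 °C → rt
Reagents that add atoms: none
Why: Fluoride-mediated desilylation under buffered, non-basic conditions frees the C9 hydroxyl without conjugate addition to the α-methylene lactone and without loss of the acetonide.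

Step 20
Reactants: 30 9β-hydroxy lactone acetonide; 31 angelic acid ((Z)-2-methylbut-2-enoic acid)
Product: 33 9β-angeloyloxy lactone acetonide, via angelic 2,4,6-trichlorobenzoic anhydride 32 (not isolated)
Conditions: 2,4,6-Cl3C6H2COCl, Et3N, PhMe, rt; then 30, PhMe, 70 °C
Reagents that add atoms: none
Why: Yamaguchi-type esterification through the mixed anhydride acylates the hindered secondary alcohol with retention at C9 and, without a nucleophilic catalyst, should not isomerise the Z ester to the tiglate.

Step 21
Reactants: 33
Product: 34 CNP0229085.1, (2S,3R,4Z,6R,7S,9S,10R)-9-angeloyloxy-2,3-dihydroxy-germacra-4,11(13)-dien-12,6-olide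
Conditions: AcOH/H2O/THF (3:1:1), 40 °C
Reagents that add atoms: none
Why: Acid-catalysed hydrolysis of the isopropylidene ketal (acetonide cleavage) releases the 2,3-diol under conditions mild enough for the angelate, the allylic alcohol and the α-methylene lactone.

Compound list
1 | sodium cyclopentadienide | [Na+].[cH-]1cccc1 | starting material
2 | trichloroacetyl chloride | ClC(=O)C(Cl)(Cl)Cl | starting material
3 | 5-methylcyclopenta-1,3-diene | CC1C=CC=C1 | intermediate
4 | dichloroketene | O=C=C(Cl)Cl | intermediate
5 | rac-7,7-dichloro-4-methylbicyclo[3.2.0]hept-2-en-6-one (cis-fused, methyl anti to the cyclobutanone) | C[C@H]1C=C[C@H]2[C@@H]1C(=O)C2(Cl)Cl | intermediate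
6 | 4-methyltropolone | O=C1C=CC=C(C)C=C1O | intermediate
7 | 2-[(4-methoxybenzyl)oxy]-4-methyltropone | COc1ccc(COC2=CC(C)=CC=CC2=O)cc1 | intermediate
8 | 3-methylbut-3-en-2-one | CC(=O)C(C)=C | starting material
9 | 2-(tert-butyldimethylsilyloxy)-3-methylbuta-1,3-diene | C=C(C)C(=C)O[Si](C)(C)C(C)(C)C | intermediate
10 | [6+4] adduct, bicyclo[4.4.1]undeca-2,4,8-trien-11-one (C2–OPMB bridgehead, C4 and C10 methyls, C9 OTBS enol ether, C11 bridge β, 7α-H) | O=C1[C@]2(OCc3ccc(OC)cc3)/C=C(C)\C=C/[C@H]1C/C(O[Si](C)(C)C(C)(C)C)=C(C)\C2 | intermediate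
11 | 9,11-diketone, 10α-methyl (endo) epimer | O=C1[C@]2(OCc3ccc(OC)cc3)/C=C(C)\C=C/[C@H]1CC(=O)[C@@H](C)C2 | intermediate
12 | 9,11-diketone, 10β-methyl (exo) | O=C1[C@]2(OCc3ccc(OC)cc3)/C=C(C)\C=C/[C@H]1CC(=O)[C@H](C)C2 | intermediate
13 | 9α-hydroxy 11-ketone, 10β-methyl | O=C1[C@]2(OCc3ccc(OC)cc3)/C=C(C)\C=C/[C@H]1C[C@@H](O)[C@H](C)C2 | intermediate
14 | 9β-(4-nitrobenzoate) | O=C1[C@]2(OCc3ccc(OC)cc3)/C=C(C)\C=C/[C@H]1C[C@H](OC(=O)c3ccc(cc3)[N+](=O)[O-])[C@H](C)C2 | intermediate
15 | 9β-hydroxy 11-ketone | O=C1[C@]2(OCc3ccc(OC)cc3)/C=C(C)\C=C/[C@H]1C[C@H](O)[C@H](C)C2 | intermediate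
16 | 9β-OTBS 11-ketone | O=C1[C@]2(OCc3ccc(OC)cc3)/C=C(C)\C=C/[C@H]1C[C@H](O[Si](C)(C)C(C)(C)C)[C@H](C)C2 | intermediate
17 | 3β,6β-epidioxide of 16 | O=C1[C@]2(OCc3ccc(OC)cc3)[C@@H]3OO[C@@H](C=C3C)[C@H]1C[C@H](O[Si](C)(C)C(C)(C)C)[C@H](C)C2 | intermediate
18 | bridgehead 2-hydroxy 11-ketone endoperoxide | O=C1[C@]2(O)[C@@H]3OO[C@@H](C=C3C)[C@H]1C[C@H](O[Si](C)(C)C(C)(C)C)[C@H](C)C2 | intermediate
19 | ring-opened 2-oxo 3β,6β-epidioxy methyl ester (7β-CO2Me, 9β-OTBS, 10β-Me) | COC(=O)[C@@H]1C[C@H](O[Si](C)(C)C(C)(C)C)[C@H](C)CC(=O)[C@@H]2OO[C@H]1C=C2C | intermediate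
20 | 3β,6β-dihydroxy-2-ketone methyl ester | COC(=O)[C@@H]1C[C@H](O[Si](C)(C)C(C)(C)C)[C@H](C)CC(=O)[C@H](O)/C(C)=C\[C@@H]1O | intermediate
21 | 2β,3β,6β-triol methyl ester | COC(=O)[C@@H]1C[C@H](O[Si](C)(C)C(C)(C)C)[C@H](C)C[C@H](O)[C@H](O)/C(C)=C\[C@@H]1O | intermediate
22 | 2,3-acetonide 6-O-MOP methyl ester | COC(=O)[C@@H]1C[C@H](O[Si](C)(C)C(C)(C)C)[C@H](C)C[C@@H]2OC(C)(C)O[C@@H]2/C(C)=C\[C@@H]1OC(C)(C)OC | intermediate
23 | Weinreb amide of 22 | CON(C)C(=O)[C@@H]1C[C@H](O[Si](C)(C)C(C)(C)C)[C@H](C)C[C@@H]2OC(C)(C)O[C@@H]2/C(C)=C\[C@@H]1OC(C)(C)OC | intermediate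
24 | 7β-acetyl compound (methyl ketone) | CC(=O)[C@@H]1C[C@H](O[Si](C)(C)C(C)(C)C)[C@H](C)C[C@@H]2OC(C)(C)O[C@@H]2/C(C)=C\[C@@H]1OC(C)(C)OC | intermediate
25 | 6-O-MOP enol triflate | C=C(OS(=O)(=O)C(F)(F)F)[C@@H]1C[C@H](O[Si](C)(C)C(C)(C)C)[C@H](C)C[C@@H]2OC(C)(C)O[C@@H]2/C(C)=C\[C@@H]1OC(C)(C)OC | intermediate
26 | 6β-hydroxy enol triflate | C=C(OS(=O)(=O)C(F)(F)F)[C@@H]1C[C@H](O[Si](C)(C)C(C)(C)C)[C@H](C)C[C@@H]2OC(C)(C)O[C@@H]2/C(C)=C\[C@@H]1O | intermediate
27 | 6α-(4-nitrobenzoate) enol triflate | C=C(OS(=O)(=O)C(F)(F)F)[C@@H]1C[C@H](O[Si](C)(C)C(C)(C)C)[C@H](C)C[C@@H]2OC(C)(C)O[C@@H]2/C(C)=C\[C@H]1OC(=O)c3ccc(cc3)[N+](=O)[O-] | intermediate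
28 | 6α-hydroxy enol triflate | C=C(OS(=O)(=O)C(F)(F)F)[C@@H]1C[C@H](O[Si](C)(C)C(C)(C)C)[C@H](C)C[C@@H]2OC(C)(C)O[C@@H]2/C(C)=C\[C@H]1O | intermediate
29 | trans-fused α-methylene lactone, 2,3-acetonide, 9β-OTBS | C=C1C(=O)O[C@@H]2/C=C(/C)[C@H]3OC(C)(C)O[C@H]3C[C@@H](C)[C@@H](O[Si](C)(C)C(C)(C)C)C[C@@H]12 | intermediate
30 | 9β-hydroxy lactone acetonide | C=C1C(=O)O[C@@H]2/C=C(/C)[C@H]3OC(C)(C)O[C@H]3C[C@@H](C)[C@@H](O)C[C@@H]12 | intermediate
31 | angelic acid | C/C=C(/C)C(=O)O | starting material
32 | angelic 2,4,6-trichlorobenzoic anhydride | C/C=C(/C)C(=O)OC(=O)c1c(Cl)cc(Cl)cc1Cl | intermediate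
33 | 9β-angeloyloxy lactone acetonide | C=C1C(=O)O[C@@H]2/C=C(/C)[C@H]3OC(C)(C)O[C@H]3C[C@@H](C)[C@@H](OC(=O)/C(C)=C\C)C[C@@H]12 | intermediate
34 | CNP0229085.1 | C=C1C(=O)O[C@@H]2/C=C(/C)[C@@H](O)[C@@H](O)C[C@@H](C)[C@@H](OC(=O)/C(C)=C\C)C[C@@H]12 | target

Total step count: 21. Longest linear sequence: 20 steps (steps 1–3 and 5–21, from sodium cyclopentadienide).

Steps most likely to fail

Step 5 (the proposed new method). The chiral Lewis acid may discriminate the two tropone faces poorly, the adduct (itself an α-alkoxy ketone) may hold the copper and stop turnover, or the zwitterion may collapse by silyl transfer or by [8+2] or [4+2] closure. Fallback: 7 and 9 are combined under achiral Lewis-acid promotion (ZnCl2 or Et2AlCl, CH2Cl2), the known racemic mode of tropone–diene [6+4] cycloaddition, which gives 10 together with its enantiomer, ent-adduct F1. Steps 6 and 7 are run unchanged on the racemate, which carries the mirror-image series along: transient 10-epi ent-diketone F2, ent-diketone F3 and ent-alcohol F4, beside 12 and 13. In step 8 the 4-nitrobenzoic acid is replaced by (S)-O-methylmandelic acid, so that the Mitsunobu inversion gives two diastereomeric 9β-esters, the (S)-O-methylmandelate of 15 F5 and the (S)-O-methylmandelate of the enantiomeric alcohol F6. These are separated by chromatography or crystallisation, and methanolysis (K2CO3, MeOH) of F5 returns the route at 15.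

Step 17. The allylic oxyphosphonium ion at C6 may eliminate to a diene, ionise, or be attacked at the allylic terminus instead of being displaced with clean inversion. Fallback: inversion and ring closure are merged in an intramolecular displacement by the carboxylate. Step 16 is stopped before the acidic stage so that 25 is isolated; palladium-catalysed hydroxycarbonylation (Pd(OAc)2, dppf, KOAc, CO, DMF/H2O) of 25 gives the 6-O-MOP acrylic acid F7. Cold acidic methanolysis (PPTS, MeOH, 0 °C) gives the 6β-hydroxy acrylic acid F8, which is used at once because γ-hydroxy acids tend to lactonise with retention. Mitsunobu lactonisation (PPh3, DIAD, dilute toluene) then closes the trans-lactone with inversion at C6 and returns the route at 29.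

Step 8. The hindered axial 9α-oxyphosphonium ion may undergo E2 elimination, or the alcohol may be acylated with retention through an acyloxyphosphonium ion. Fallback: C9 is corrected under thermodynamic instead of kinetic control. Oppenauer–Meerwein–Ponndorf–Verley equilibration of 13 (Al(Oi-Pr)3, catalytic acetone, i-PrOH/toluene, 80 °C) interconverts the C9 epimers through 12 by reversible hydride transfer and should settle on the equatorial 9β-alcohol 15, which lacks the 1,3-syn interaction with C6. The hindered bridging C11 ketone is expected to react much more slowly. This fallback makes no new compound (F0) and rejoins the route at 15.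

Further compounds
F1 | step 5 | ent-adduct (enantiomer of 10) | O=C1[C@@]2(OCc3ccc(OC)cc3)/C=C(C)\C=C/[C@@H]1C/C(O[Si](C)(C)C(C)(C)C)=C(C)\C2
F2 | step 5 | 10-epi ent-diketone (enantiomer of 11) | O=C1[C@@]2(OCc3ccc(OC)cc3)/C=C(C)\C=C/[C@@H]1CC(=O)[C@H](C)C2
F3 | step 5 | ent-diketone (enantiomer of 12) | O=C1[C@@]2(OCc3ccc(OC)cc3)/C=C(C)\C=C/[C@@H]1CC(=O)[C@@H](C)C2
F4 | step 5 | ent-alcohol (enantiomer of 13) | O=C1[C@@]2(OCc3ccc(OC)cc3)/C=C(C)\C=C/[C@@H]1C[C@H](O)[C@@H](C)C2
F5 | step 5 | (S)-O-methylmandelate of 15 | O=C1[C@]2(OCc3ccc(OC)cc3)/C=C(C)\C=C/[C@H]1C[C@H](OC(=O)[C@@H](OC)c3ccccc3)[C@H](C)C2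
F6 | step 5 | (S)-O-methylmandelate of the enantiomeric alcohol | O=C1[C@@]2(OCc3ccc(OC)cc3)/C=C(C)\C=C/[C@@H]1C[C@@H](OC(=O)[C@@H](OC)c3ccccc3)[C@@H](C)C2
F7 | step 17 | 6-O-MOP acrylic acid | C=C(C(O)=O)[C@@H]1C[C@H](O[Si](C)(C)C(C)(C)C)[C@H](C)C[C@@H]2OC(C)(C)O[C@@H]2/C(C)=C\[C@@H]1OC(C)(C)OC
F8 | step 17 | 6β-hydroxy acrylic acid | C=C(C(O)=O)[C@@H]1C[C@H](O[Si](C)(C)C(C)(C)C)[C@H](C)C[C@@H]2OC(C)(C)O[C@@H]2/C(C)=C\[C@@H]1O
F0 | step 8 | none | none
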